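## Structural features

Compound 13 is a flavanone: a benzo ring A fused to a dihydropyranone ring C (O1, C2, C3, C4, C4a, C8a), with a 3,4-dimethoxyphenyl ring B on C2. Ring A carries 5-OH, 6-OMe and 7-OMe on adjacent carbons and O1 on C8a, so that only C8 bears hydrogen; the 5-OH is hydrogen-bonded to the C4 carbonyl. C2 (S) is the only stereocentre and has no stereogenic neighbour, so the problem is one of absolute configuration alone. The fragile element is the C2–O1 bond. It is β to the ketone, so base can open it by retro-oxa-Michael reaction, and it is a 3,4-dimethoxybenzylic aryl ether, so acid can ionise it; either path racemises C2. The real difficulty is to set C2 and keep it while the ketone and the free 5-OH are put in place, and to tell O5 apart from four other methyl ethers. The key step uses the aryl–oxygen bond C8a–O1 of ring C: it can be closed from the arene side, so the C2–O bond made by an asymmetric ketone reduction enters the ring untouched. Two further features serve the end game: C4 is a benzylic CH2 activated by O1, 5-OMe and 7-OMe, and 5-OMe is the only ether peri to the future carbonyl.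

## Logic of the disconnections

13 ⇒ 12. The O5–H bond is traced back to an O5–CH3 bond. With every phenolic oxygen methylated, no free phenol has to pass through base, hydride or palladium, and O5 alone can form a chelate with a Lewis acid and the C4 carbonyl. The gain is one uniform protecting pattern. The demand is that the forward cleavage removes one methyl group out of five without opening ring C.

12 ⇒ 10. The C4=O bond is removed, back to C4H2 (11 lies between them in the forward sense). Without a carbonyl β to O1, 10 and all earlier compounds cannot suffer retro-oxa-Michael or aldol-type cleavage, so C2 is safe in every basic step. Ring C becomes a plain cyclic benzylic ether. The forward oxidation must choose C4–H over C2–H and end at the ketone.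

10 ⇒ 9. The C8a–O1 bond is cut. It is the one bond of ring C whose formation leaves all four bonds at C2 alone. Ring C opens to a three-carbon chain and the stereocentre becomes a simple secondary benzylic alcohol. The forward C(aryl)–O coupling must outrun β-hydride elimination, and C8a needs a leaving group that survives the preceding steps.

9 ⇒ 8. The C2–H bond of the carbinol is cut, back to the ketone. An aryl alkyl ketone is a well-behaved substrate for catalyst-controlled reduction. The only stereocentre disappears and everything before is achiral. The forward step needs high facial selectivity and must tolerate the aryl sulfonate.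

8 ⇒ 7. The O–S bond of the sulfonate is cut, back to the phenol. The leaving group is put on only after all steps that would endanger it. The forward step must sulfonylate the phenol oxygen and not the ketone enol.

7 ⇒ 6. The C3–H and C4–H bonds are removed, back to the C3=C4 alkene. The enone is the retron of a carbonyl condensation. The forward reduction must saturate the alkene and spare the aryl ketone.

6 ⇒ 3 + 4. The C3=C4 bond is cut. This divides the skeleton into ring A with C4 and ring B with C2 and C3, two pieces of equal size. The forward condensation must work on a free ortho-phenoxide aldehyde and must avoid acid.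

3 ⇒ 1. The C4–C4a bond is cut. The two ortho positions of 1 are equivalent and the para position is blocked, so no regiochemical question arises. The forward step must be an ortho-selective mono-formylation.

## Other disconnections considered

Alternative 1: The cut removes ring A altogether: C8–C7 and C4a–C5 are disconnected, leading back to (2S)-2-(3,4-dimethoxyphenyl)-6-methyl-2,3-dihydro-4H-pyran-4-one A1 and dimethyl methoxymalonate A2. In the forward sense the extended lithium enolate of A1 would be acylated at the methyl carbon by one ester of A2, and C4a would then attack the second ester in a Claisen step. Aromatisation would give (2S)-5,7-dihydroxy-6-methoxy-2-(3,4-dimethoxyphenyl)chroman-4-one A3, and selective methylation of the unchelated 7-OH would give 13.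
- In favour: the C4 carbonyl is present from the start, 6-OMe comes with A2, and O5 and O7 emerge free and differ in acidity. No late C–H oxidation and no Lewis-acid demethylation are needed. On oxidation-state economy and on the O5 problem this plan is the better one.
- Against: kinetic deprotonation of a dihydropyranone of this kind is expected at C3 and not at the vinylogous methyl group. The C3 enolate can expel O1 and reclose, which would scramble C2 in the key step itself. The double acylation through a β-tricarbonyl intermediate has no close precedent on this substrate class.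
- Comparison: about five to six steps including a separate asymmetric synthesis of A1, against eight, so it is shorter if the annulation works. Its configurational risk lies inside the key step, whereas the chosen ring closure is stereoretentive by mechanism.

Alternative 2: The cut takes out O1–C2 and C3–C4 and divides ring C between 2-(dimethoxymethyl)-3,4,5-trimethoxyphenol A4 (one acetalisation from 3) and 3,4-dimethoxystyrene A5. A chiral Brønsted acid would ionise A4 to its methoxy-substituted ortho-quinone methide, which would add A5 in an inverse-demand [4+2] cycloaddition. The product would be (2S,4S)-2-(3,4-dimethoxyphenyl)-4,5,6,7-tetramethoxychromane A6 (2,4-cis). Hydrolysis of the C4 ether and oxidation would lead to 12, and step 8 to 13.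
- In favour: both ring-C bonds, the ring and C2 are formed in one step from two simple partners, and C4 arrives oxygenated. The polarity is matched, and the racemic Lewis-acid union of salicylaldehyde acetals with styrenes is an established reaction type. On convergence, on step count (about six from 1) and on the C4 oxidation level it is the better plan.
- Against: enantiocontrol would rest on an ion pair. With so electron-rich a styrene the addition is likely to be stepwise through a 3,4-dimethoxybenzylic cation, which loosens the transition state. A6 also holds two acid-ionisable benzylic ethers in the acid that formed it, so C2 could equilibrate.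
- Comparison: the end game is equal (the same demethylation). The chosen plan sets C2 in a ketone reduction of a well-understood type and never touches it again, which is the stronger answer to the main difficulty.

Alternative 3: The cut is the C3=C4 bond of (2S)-5,6,7-trimethoxy-2-(3,4-dimethoxyphenyl)-2H-chromene A8, leading back to 1-{[(1S)-1-(3,4-dimethoxyphenyl)prop-2-en-1-yl]oxy}-2-ethenyl-3,4,5-trimethoxybenzene A7. The second-generation Grubbs catalyst would close ring C with loss of ethylene. Wacker oxidation, or Mukaiyama hydration followed by oxidation, would take A8 to 12.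
- In favour: ring-closing metathesis to 2H-chromenes is dependable and tolerant. The alkene fixes where the oxygen at C4 must go, so the choice between C4–H and C2–H does not arise. On regiocontrol of the C4 oxygen it is the better plan, and on step count (about seven to eight from 1) it is equal.
- Against: the stereocentre of A7 is secondary, allylic and 3,4-dimethoxybenzylic at once and carries an aryloxy leaving group. Making that C–O bond by substitution (for example allylic etherification with [Ir(cod)Cl]2 and a chiral phosphoramidite) and keeping it are both exposed to ionisation and to [3,3] rearrangement. A8 can also open by electrocyclic ring opening or lose hydride toward a benzopyrylium ion.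
- Comparison: the chosen plan never makes the C2–O bond by substitution and never has C2 allylic, so it is safer on configuration at equal length.

Key step: step 6

Remark: flavanone numbering (O1, C2–C4, C4a, C5–C8, C8a) is used for all compounds, open-chain ones included; the descriptor at C2 stays (S) from 9 to 13 because the ranking O > aryl > CH2 > H does not change.

## Route

Step 1
Reactants: 1 3,4,5-trimethoxyphenol
Product: 3 2-hydroxy-4,5,6-trimethoxybenzaldehyde, via 2-(hydroxymethyl)-3,4,5-trimethoxyphenol 2 (not isolated)
Conditions: MgCl2 (1.5 equiv), Et3N (3.75 equiv), (CH2O)n (6 equiv), MeCN, reflux; 1 M HCl work-up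
Reagents that add atoms: formaldehyde (as paraformaldehyde), C=O
Why: Casnati–Skattebøl ortho-formylation: the magnesium phenoxide delivers formaldehyde to the ortho carbon only (both ortho positions are equivalent, para is blocked), and 2 is oxidised in the flask by a second formaldehyde through an Oppenauer-type hydride transfer.

Step 2
Reactants: 3 2-hydroxy-4,5,6-trimethoxybenzaldehyde; 4 3,4-dimethoxyacetophenone
Product: 6 (2E)-1-(3,4-dimethoxyphenyl)-3-(2-hydroxy-4,5,6-trimethoxyphenyl)prop-2-en-1-one, via racemic aldol adduct 5 (not isolated)
Conditions: KOH (5 equiv), EtOH, rt to 40 °C; AcOH to pH 6 at 0 °C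
Reagents that add atoms: none
Why: Claisen–Schmidt condensation: 3 has no α-hydrogen and 4 is the only enolisable partner, and aldol 5 dehydrates by E1cB to the (E)-enone. The work-up is kept near neutral because strong acid would cyclise the ortho-hydroxy enone to a benzopyrylium salt.

Step 3
Reactants: 6 (2E)-1-(3,4-dimethoxyphenyl)-3-(2-hydroxy-4,5,6-trimethoxyphenyl)prop-2-en-1-one
Product: 7 1-(3,4-dimethoxyphenyl)-3-(2-hydroxy-4,5,6-trimethoxyphenyl)propan-1-one
Conditions: H2 (1 atm), 5% Pd/C, Ph2S (0.01 equiv), EtOAc, rt
Reagents that add atoms: none
Why: Heterogeneous hydrogenation of the conjugated alkene; the sulfide-moderated palladium on carbon should leave the electron-rich aryl ketone and the aryl ethers alone, and the neutral medium keeps the hydroxy enone open.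

Step 4
Reactants: 7 1-(3,4-dimethoxyphenyl)-3-(2-hydroxy-4,5,6-trimethoxyphenyl)propan-1-one
Product: 8 2-[3-(3,4-dimethoxyphenyl)-3-oxopropyl]-3,4,5-trimethoxyphenyl trifluoromethanesulfonate
Conditions: PhNTf2 (1.1 equiv), Et3N (2 equiv), DMAP (0.1 equiv), CH2Cl2, 0 °C to rt
Reagents that add atoms: N-phenylbis(trifluoromethanesulfonimide), FC(F)(F)S(=O)(=O)N(c1ccccc1)S(=O)(=O)C(F)(F)F
Why: O-Sulfonylation of the phenoxide by a triflimide, a mild triflyl donor that does not form an enol triflate from the ketone under amine base. The open keto-phenol and any cyclic hemiketal both react through the phenoxide.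

Step 5
Reactants: 8 2-[3-(3,4-dimethoxyphenyl)-3-oxopropyl]-3,4,5-trimethoxyphenyl trifluoromethanesulfonate
Product: 9 2-[(3S)-3-(3,4-dimethoxyphenyl)-3-hydroxypropyl]-3,4,5-trimethoxyphenyl trifluoromethanesulfonate
Conditions: (R)-2-methyl-CBS-oxazaborolidine (0.15 equiv), BH3·SMe2 (1.0 equiv), THF, −20 °C; MeOH, then aq NH4Cl
Reagents that add atoms: none
Why: Corey–Bakshi–Shibata reduction: the ketone binds the catalyst boron with the aryl group as the large substituent and the CH2CH2Ar chain as the small one, and the borane held on nitrogen delivers hydride to the Re face. The (R)-catalyst should therefore give the (S)-carbinol, as it does with acetophenone; the aryl triflate is inert to borane.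

Step 6
Reactants: 9 2-[(3S)-3-(3,4-dimethoxyphenyl)-3-hydroxypropyl]-3,4,5-trimethoxyphenyl trifluoromethanesulfonate
Product: 10 (2S)-2-(3,4-dimethoxyphenyl)-5,6,7-trimethoxychromane
Conditions: Pd(OAc)2 (5 mol %), 2-(di-tert-butylphosphino)-1,1'-binaphthyl (6 mol %), Cs2CO3 (1.5 equiv), toluene, 70 °C
Reagents that add atoms: none
Why: Zerovalent palladium, formed in the flask from Pd(OAc)2 and the phosphine, inserts into the C8a–OTf bond; the C2 hydroxyl binds to palladium and is deprotonated by Cs2CO3, and C(aryl)–O reductive elimination from the aryl(alkoxo)palladium chelate forms C8a–O1. The closest known reaction type is the palladium-catalysed intramolecular etherification of ortho-halo- or ortho-sulfonyloxy-arylalkanols bearing a secondary carbinol, which gives 2-substituted chromans. Ring C is closed in this reductive elimination: the alkoxide oxygen is joined to the sp2 carbon C8a from a seven-membered palladacycle, so the new ring is six-membered. No stereocentre is created; C2 keeps the (S) configuration of step 5 because none of its four bonds is made or broken. The selectivity needed is reductive elimination over β-hydride elimination of the palladium alkoxide; the bulky, electron-rich di-tert-butylbiarylphosphine keeps palladium low-coordinate and speeds C–O bond formation, and the short tether favours the six-membered closure. The weak, poorly soluble carbonate in toluene spares the S–O bond of the triflate, and since 9 has no carbonyl group neither retro-aldol cleavage nor elimination can intervene.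

Step 7
Reactants: 10 (2S)-2-(3,4-dimethoxyphenyl)-5,6,7-trimethoxychromane
Product: 12 (2S)-2-(3,4-dimethoxyphenyl)-5,6,7-trimethoxychroman-4-one, via flavan-4-ol 11 (not isolated)
Conditions: DDQ (2.5 equiv), CH2Cl2/pH 7 phosphate buffer (10:1), 0 °C to rt
Reagents that add atoms: water, O
Why: DDQ benzylic oxidation: the quinone pairs with the more electron-rich ring A and takes hydride from its only benzylic carbon, C4, giving a cation stabilised by O1, 5-OMe and 7-OMe that water traps as 11. This electron-rich benzylic alcohol is oxidised by a second DDQ to the aryl ketone, after which ring A is deactivated and the reaction should stop.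

Step 8
Reactants: 12 (2S)-2-(3,4-dimethoxyphenyl)-5,6,7-trimethoxychroman-4-one
Product: 13 (2S)-2-(3,4-dimethoxyphenyl)-5-hydroxy-6,7-dimethoxychroman-4-one
Conditions: BCl3 (1.2 equiv, 1 M in CH2Cl2), CH2Cl2, −78 to −20 °C; H2O, 0 °C
Reagents that add atoms: none
Why: Chelation-controlled ether cleavage: BCl3 binds the C4 carbonyl, the peri 5-OMe closes a six-membered boron chelate and chloride removes its methyl group by SN2, while the other four ethers cannot chelate. Low temperature and near-stoichiometric reagent are chosen to keep ring C closed and C2 intact.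

## Compound list

1 | 3,4,5-trimethoxyphenol | COc1cc(O)cc(OC)c1OC | starting material
2 | 2-(hydroxymethyl)-3,4,5-trimethoxyphenol | COc1cc(O)c(CO)c(OC)c1OC | intermediate (not isolated)
3 | 2-hydroxy-4,5,6-trimethoxybenzaldehyde | COc1cc(O)c(C=O)c(OC)c1OC | intermediate
4 | 3,4-dimethoxyacetophenone | CC(=O)c1ccc(OC)c(OC)c1 | starting material
5 | 1-(3,4-dimethoxyphenyl)-3-hydroxy-3-(2-hydroxy-4,5,6-trimethoxyphenyl)propan-1-one (racemic) | COc1ccc(C(=O)CC(O)c2c(O)cc(OC)c(OC)c2OC)cc1OC | intermediate (not isolated)
6 | (2E)-1-(3,4-dimethoxyphenyl)-3-(2-hydroxy-4,5,6-trimethoxyphenyl)prop-2-en-1-one | COc1ccc(C(=O)/C=C/c2c(O)cc(OC)c(OC)c2OC)cc1OC | intermediate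
7 | 1-(3,4-dimethoxyphenyl)-3-(2-hydroxy-4,5,6-trimethoxyphenyl)propan-1-one | COc1ccc(C(=O)CCc2c(O)cc(OC)c(OC)c2OC)cc1OC | intermediate
8 | 2-[3-(3,4-dimethoxyphenyl)-3-oxopropyl]-3,4,5-trimethoxyphenyl trifluoromethanesulfonate | COc1ccc(C(=O)CCc2c(OS(=O)(=O)C(F)(F)F)cc(OC)c(OC)c2OC)cc1OC | intermediate
9 | 2-[(3S)-3-(3,4-dimethoxyphenyl)-3-hydroxypropyl]-3,4,5-trimethoxyphenyl trifluoromethanesulfonate | COc1ccc([C@@H](O)CCc2c(OS(=O)(=O)C(F)(F)F)cc(OC)c(OC)c2OC)cc1OC | intermediate
10 | (2S)-2-(3,4-dimethoxyphenyl)-5,6,7-trimethoxychromane | COc1ccc([C@@H]2CCc3c(cc(OC)c(OC)c3OC)O2)cc1OC | intermediate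
11 | (2S)-2-(3,4-dimethoxyphenyl)-5,6,7-trimethoxychroman-4-ol (C4 epimers) | COc1ccc([C@@H]2CC(O)c3c(cc(OC)c(OC)c3OC)O2)cc1OC | intermediate (not isolated)
12 | (2S)-2-(3,4-dimethoxyphenyl)-5,6,7-trimethoxychroman-4-one | COc1ccc([C@@H]2CC(=O)c3c(cc(OC)c(OC)c3OC)O2)cc1OC | intermediate
13 | (2S)-2-(3,4-dimethoxyphenyl)-5-hydroxy-6,7-dimethoxychroman-4-one | COc1ccc([C@@H]2CC(=O)c3c(cc(OC)c(OC)c3O)O2)cc1OC | target

Total step count: 8. Longest linear sequence: 8 steps (1 to 13; 4 enters in step 2).

## Least certain steps

**Step 6 (key step).** What may go wrong: β-hydride elimination from the palladium alkoxide, which oxidises the carbinol and reduces C8a, and base-induced cleavage of the S–O bond of the triflate. Both gain ground because reductive elimination from so electron-rich an aryl group is slow.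

Fallback (sets out from 7, returns at 10): ring C is closed at the other end, O1–C2, by substitution with inversion. Reduction of 7 with (S)-2-methyl-CBS-oxazaborolidine and BH3·SMe2 (2 equiv, the phenol consumes one) should give (1R)-1-(3,4-dimethoxyphenyl)-3-(2-hydroxy-4,5,6-trimethoxyphenyl)propan-1-ol F1. Intramolecular Mitsunobu etherification (PPh3, DIAD, THF, 0 °C) would let the phenol displace the activated (R)-carbinol with inversion to give 10. Partial ionisation at the dimethoxybenzylic carbon is the weakness of this closure and the reason it is second choice.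

**Step 7.** What may go wrong: hydride abstraction at C2, a 3,4-dimethoxybenzylic ether position, in place of C4; or loss of a C3 proton from the C4 cation followed by further dehydrogenation of ring C toward a benzopyrylium ion before water adds.

Fallback (sets out from 3, returns at 12): the oxygen at C4 is brought in with the aldehyde carbon instead of by C–H oxidation.
- 3 is triflated (Tf2O, pyridine, CH2Cl2, 0 °C) to 2-formyl-3,4,5-trimethoxyphenyl trifluoromethanesulfonate F2.
- The lithium enolate of 4 (LiN(iPr)2, THF, −78 °C) adds to give the racemic aldol 2-[3-(3,4-dimethoxyphenyl)-1-hydroxy-3-oxopropyl]-3,4,5-trimethoxyphenyl trifluoromethanesulfonate F3.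
- TBSOTf and 2,6-lutidine convert it into the silyl ether F4.
- Reduction as in step 5 should give the (3S)-alcohol F5 as both C1 epimers.
- The conditions of step 6 close it to the 4-silyloxyflavan F6.
- Bu4NF frees the C4 alcohol 11, and Dess–Martin periodinane oxidises 11 to 12, where the C4 epimers converge.

**Step 8.** What may go wrong: opening of ring C while boron sits on the C4 carbonyl, by ionisation of the 3,4-dimethoxybenzylic C2–O1 bond or by retro-oxa-Michael cleavage, with loss of configuration at C2. Cleavage of a second ether is the lesser concern.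

Fallback (sets out from 3, returns at 13): the ether at the future O5 is cleaved while the molecule is still achiral, and O5 is carried as a methoxymethyl ether that comes off in dilute acid.
- 3 is triflated to F2 as described under step 7.
- BCl3 (CH2Cl2, −78 °C) cleaves only the methyl ether chelated to the formyl group and should give the phenol 2-formyl-3-hydroxy-4,5-dimethoxyphenyl trifluoromethanesulfonate F7.
- MOMCl and iPr2NEt convert it into the methoxymethyl ether F8.
- Because hydroxide would attack the triflate, the enone is made in two stages: the lithium enolate of 4 (LiN(iPr)2, THF, −78 °C) gives the racemic aldol F9, and MsCl/Et3N dehydrates it to the (E)-enone F10.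
- Hydrogenation with RhCl(PPh3)3, which leaves the aryl triflate alone, gives the saturated ketone F11, and reduction as in step 5 the (S)-alcohol F12.
- The conditions of step 6 close it to the flavan F13, and DDQ/water as in step 7 gives, through the flavan-4-ol F14 formed in the flask, the flavanone F15.
- HCl in MeOH at rt removes the methoxymethyl group to give 13.

## Further compounds

F1 | step 6 | (1R)-1-(3,4-dimethoxyphenyl)-3-(2-hydroxy-4,5,6-trimethoxyphenyl)propan-1-ol | COc1ccc([C@H](O)CCc2c(O)cc(OC)c(OC)c2OC)cc1OC
F2 | step 7 | 2-formyl-3,4,5-trimethoxyphenyl trifluoromethanesulfonate | COc1cc(OS(=O)(=O)C(F)(F)F)c(C=O)c(OC)c1OC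
F3 | step 7 | 2-[3-(3,4-dimethoxyphenyl)-1-hydroxy-3-oxopropyl]-3,4,5-trimethoxyphenyl trifluoromethanesulfonate (racemic) | COc1ccc(C(=O)CC(O)c2c(OS(=O)(=O)C(F)(F)F)cc(OC)c(OC)c2OC)cc1OC
F4 | step 7 | 2-[1-{[tert-butyl(dimethyl)silyl]oxy}-3-(3,4-dimethoxyphenyl)-3-oxopropyl]-3,4,5-trimethoxyphenyl trifluoromethanesulfonate (racemic) | COc1ccc(C(=O)CC(O[Si](C)(C)C(C)(C)C)c2c(OS(=O)(=O)C(F)(F)F)cc(OC)c(OC)c2OC)cc1OC
F5 | step 7 | 2-[(3S)-1-{[tert-butyl(dimethyl)silyl]oxy}-3-(3,4-dimethoxyphenyl)-3-hydroxypropyl]-3,4,5-trimethoxyphenyl trifluoromethanesulfonate (C1 epimers) | COc1ccc([C@@H](O)CC(O[Si](C)(C)C(C)(C)C)c2c(OS(=O)(=O)C(F)(F)F)cc(OC)c(OC)c2OC)cc1OC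
F6 | step 7 | tert-butyl{[(2S)-2-(3,4-dimethoxyphenyl)-5,6,7-trimethoxychroman-4-yl]oxy}dimethylsilane (C4 epimers) | COc1ccc([C@@H]2CC(O[Si](C)(C)C(C)(C)C)c3c(cc(OC)c(OC)c3OC)O2)cc1OC
F7 | step 8 | 2-formyl-3-hydroxy-4,5-dimethoxyphenyl trifluoromethanesulfonate | COc1cc(OS(=O)(=O)C(F)(F)F)c(C=O)c(O)c1OC
F8 | step 8 | 2-formyl-4,5-dimethoxy-3-(methoxymethoxy)phenyl trifluoromethanesulfonate | COCOc1c(OC)c(OC)cc(OS(=O)(=O)C(F)(F)F)c1C=O
F9 | step 8 | 2-[3-(3,4-dimethoxyphenyl)-1-hydroxy-3-oxopropyl]-4,5-dimethoxy-3-(methoxymethoxy)phenyl trifluoromethanesulfonate (racemic) | COc1ccc(C(=O)CC(O)c2c(OS(=O)(=O)C(F)(F)F)cc(OC)c(OC)c2OCOC)cc1OC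
F10 | step 8 | 2-[(1E)-3-(3,4-dimethoxyphenyl)-3-oxoprop-1-en-1-yl]-4,5-dimethoxy-3-(methoxymethoxy)phenyl trifluoromethanesulfonate | COc1ccc(C(=O)/C=C/c2c(OS(=O)(=O)C(F)(F)F)cc(OC)c(OC)c2OCOC)cc1OC
F11 | step 8 | 2-[3-(3,4-dimethoxyphenyl)-3-oxopropyl]-4,5-dimethoxy-3-(methoxymethoxy)phenyl trifluoromethanesulfonate | COc1ccc(C(=O)CCc2c(OS(=O)(=O)C(F)(F)F)cc(OC)c(OC)c2OCOC)cc1OC
F12 | step 8 | 2-[(3S)-3-(3,4-dimethoxyphenyl)-3-hydroxypropyl]-4,5-dimethoxy-3-(methoxymethoxy)phenyl trifluoromethanesulfonate | COc1ccc([C@@H](O)CCc2c(OS(=O)(=O)C(F)(F)F)cc(OC)c(OC)c2OCOC)cc1OC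
F13 | step 8 | (2S)-2-(3,4-dimethoxyphenyl)-6,7-dimethoxy-5-(methoxymethoxy)chromane | COc1ccc([C@@H]2CCc3c(cc(OC)c(OC)c3OCOC)O2)cc1OC
F14 | step 8 | (2S)-2-(3,4-dimethoxyphenyl)-6,7-dimethoxy-5-(methoxymethoxy)chroman-4-ol (C4 epimers, not isolated) | COc1ccc([C@@H]2CC(O)c3c(cc(OC)c(OC)c3OCOC)O2)cc1OC
F15 | step 8 | (2S)-2-(3,4-dimethoxyphenyl)-6,7-dimethoxy-5-(methoxymethoxy)chroman-4-one | COc1ccc([C@@H]2CC(=O)c3c(cc(OC)c(OC)c3OCOC)O2)cc1OC
A1 | alternative 1 | (2S)-2-(3,4-dimethoxyphenyl)-6-methyl-2,3-dihydro-4H-pyran-4-one | COc1ccc([C@@H]2CC(=O)C=C(C)O2)cc1OC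
A2 | alternative 1 | dimethyl methoxymalonate | COC(=O)C(OC)C(=O)OC
A3 | alternative 1 | (2S)-5,7-dihydroxy-6-methoxy-2-(3,4-dimethoxyphenyl)chroman-4-one | COc1ccc([C@@H]2CC(=O)c3c(cc(O)c(OC)c3O)O2)cc1OC
A4 | alternative 2 | 2-(dimethoxymethyl)-3,4,5-trimethoxyphenol | COC(OC)c1c(O)cc(OC)c(OC)c1OC
A5 | alternative 2 | 3,4-dimethoxystyrene | C=Cc1ccc(OC)c(OC)c1
A6 | alternative 2 | (2S,4S)-2-(3,4-dimethoxyphenyl)-4,5,6,7-tetramethoxychromane (2,4-cis) | COc1ccc([C@@H]2C[C@H](OC)c3c(cc(OC)c(OC)c3OC)O2)cc1OC
A7 | alternative 3 | 1-{[(1S)-1-(3,4-dimethoxyphenyl)prop-2-en-1-yl]oxy}-2-ethenyl-3,4,5-trimethoxybenzene | COc1ccc([C@@H](Oc2cc(OC)c(OC)c(OC)c2C=C)C=C)cc1OC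
A8 | alternative 3 | (2S)-5,6,7-trimethoxy-2-(3,4-dimethoxyphenyl)-2H-chromene | COc1ccc([C@@H]2C=Cc3c(cc(OC)c(OC)c3OC)O2)cc1OC
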